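The route rests on cutting C8 of ring A from the side-chain methylene C1''. The motif exploited is aryl C8–CH2(C1'')–CH(C2''), in which C1''=C2'' is read as a vinyl group on boron. In one operation, an enantioselective three-component conjunctive cross-coupling merges vinylmagnesium bromide, the C5 alkyl boronate of the side chain, and an aryl iodide that already holds all fifteen flavone carbons. Palladium forms C8–C1'' while the alkyl chain shifts from boron to C2'' and sets its configuration. In the iodide, ring C is masked as a silylated propargylic carbinol, so the later Zweifel exchange of boron for isopropenyl meets no carbonyl group. Oxidation and acid then close the pyranone.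

Key step: step 8

Assumption: (Rp,Rp)-MandyPhos is taken to give (R)-15 by analogy with alkyl-migration cases, and the equally available (Sp,Sp) ligand is used if the sense is opposite; compounds 8, 9 and 15–19 are mixtures of epimers at the future C4 only; flavone numbering is used for the core and C1''–C6'' for the side chain.

Step 1
Reactants: 1 2,4-dihydroxy-6-methoxybenzaldehyde
Product: 2 2,4-dihydroxy-3-iodo-6-methoxybenzaldehyde
Conditions: I2 (0.4 equiv), HIO3 (0.2 equiv), EtOH–H2O, 35 °C
Reagents that add atoms: iodine II; iodic acid O=I(=O)O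
Why: Electrophilic aromatic iodination with I2/HIO3, which in 2,4-dihydroxyaryl carbonyl compounds attacks C3 between the chelated 2-OH and the 4-OH, a site also less hindered than C5 next to the methoxy group.

Step 2
Reactants: 2 2,4-dihydroxy-3-iodo-6-methoxybenzaldehyde
Product: 3 3-iodo-6-methoxy-2,4-bis(methoxymethoxy)benzaldehyde
Conditions: NaH, MOMCl, DMF, 0 °C to rt
Reagents that add atoms: chloromethyl methyl ether COCCl
Why: Williamson-type O-alkylation of both sodium phenoxides (MOM protection); NaH also overcomes the hydrogen bond of the 2-OH, and the small acetals keep the iodide accessible.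

Step 3
Reactants: 4 2,4-dihydroxybenzaldehyde
Product: 5 2,4-bis(methoxymethoxy)benzaldehyde
Conditions: NaH, MOMCl, DMF, 0 °C to rt
Reagents that add atoms: chloromethyl methyl ether COCCl
Why: The same Williamson-type MOM protection, giving base-stable and organolithium-stable acetals on ring B.

Step 4
Reactants: 5 2,4-bis(methoxymethoxy)benzaldehyde
Product: 6 1-ethynyl-2,4-bis(methoxymethoxy)benzene
Conditions: dimethyl (1-diazo-2-oxopropyl)phosphonate, K2CO3, MeOH, rt
Reagents that add atoms: dimethyl (1-diazo-2-oxopropyl)phosphonate CC(=O)C(=[N+]=[N-])P(=O)(OC)OC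
Why: Ohira–Bestmann (Seyferth–Gilbert) homologation of an aryl aldehyde to the terminal alkyne under mild carbonate conditions that MOM ethers tolerate.

Step 5
Reactants: 6 1-ethynyl-2,4-bis(methoxymethoxy)benzene; 3 3-iodo-6-methoxy-2,4-bis(methoxymethoxy)benzaldehyde
Product: 9 triethylsilyl ether of rac-1-[3-iodo-6-methoxy-2,4-bis(methoxymethoxy)phenyl]-3-[2,4-bis(methoxymethoxy)phenyl]prop-2-yn-1-ol, via lithium acetylide 7 (not isolated), via lithium alkoxide 8 (not isolated)
Conditions: n-BuLi, THF, −78 °C; 3, −78 °C; TESCl, DMAP (cat.), −78 °C to rt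
Reagents that add atoms: chlorotriethylsilane CC[Si](Cl)(CC)CC
Why: 1,2-Addition of a lithium acetylide to an aldehyde followed by O-silylation of the alkoxide in the same flask; the carbinol carbon (future C4) is made racemic on purpose because step 11 flattens it, and acetylides do not exchange with aryl iodides.

Step 6
Reactants: 10 2-methylbut-3-en-2-ol
Product: 11 triethyl[(2-methylbut-3-en-2-yl)oxy]silane
Conditions: TESOTf, 2,6-lutidine, CH2Cl2, 0 °C
Reagents that add atoms: triethylsilyl triflate CC[Si](CC)(CC)OS(=O)(=O)C(F)(F)F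
Why: Silylation of a tertiary alcohol with a silyl triflate, needed so that no alkoxide can bind to boron in steps 7–9.

Step 7
Reactants: 11 triethyl[(2-methylbut-3-en-2-yl)oxy]silane
Product: 12 2-{3-methyl-3-[(triethylsilyl)oxy]butyl}-4,4,5,5-tetramethyl-1,3,2-dioxaborolane
Conditions: HBpin, [Ir(cod)Cl]2 (1.5 mol %), dppm (3 mol %), CH2Cl2, rt
Reagents that add atoms: pinacolborane [H]B1OC(C)(C)C(C)(C)O1
Why: Iridium-catalysed anti-Markovnikov hydroboration of a terminal alkene, with the quaternary allylic carbon reinforcing terminal selectivity.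

Step 8
Reactants: 12 2-{3-methyl-3-[(triethylsilyl)oxy]butyl}-4,4,5,5-tetramethyl-1,3,2-dioxaborolane; 13 vinylmagnesium bromide; 9 aryl iodide (triethylsilyl ether of the propargylic alcohol)
Product: 15 (R)-secondary pinacol boronate with boron on C2'' and C1'' bound to C8 of the aryl core of 9, via vinylboron ate complex 14 (not isolated)
Conditions: 12, 13, THF, 0 °C to rt; then NaOTf, DMSO, 9, Pd(OAc)2 (3 mol %), (Rp,Rp)-MandyPhos (3.6 mol %), 60 °C
Reagents that add atoms: none
Why: Pd(0)/MandyPhos inserts into the C8–I bond of 9 and NaOTf removes iodide and bromide as sodium salts, so that a cationic aryl–Pd(II) binds the vinyl π-bond of ate complex 14; this triggers a 1,2-metallate shift in which the CH2CH2C(CH3)2OTES group moves from boron to the α-carbon (future C2'') anti to palladium while the β-carbon (future C1'') becomes bound to palladium, and reductive elimination then forms the C8–C1'' bond. The closest known reaction type is the palladium-catalysed enantioselective conjunctive cross-coupling of Grignard-derived vinylboron ate complexes with aryl halides in the presence of NaOTf, which is established for primary alkyl migrating groups. No ring is closed. The only new stereocentre, C2'', is controlled by the C2-symmetric ferrocenyl bisphosphine, which selects the face of the bound vinyl group in the metallate shift; the remote racemic carbinol carbon of 9 should have no influence, so two C4 epimers of one C2'' configuration are expected. The step needs conjunctive coupling to win over direct vinyl transfer (Suzuki-type styrene formation) and over β-hydride elimination of the alkyl–Pd intermediate, which the unsubstituted vinyl group, the chelating ligand and halide removal secure, and the two ortho OMOM groups should speed up reductive elimination. Chemoselectivity rests on the C–I bond being the only site open to oxidative addition, since 9 carries no carbonyl group, its hindered internal alkyne is a poor partner for carbopalladation, and silyl and MOM ethers are inert to the weakly nucleophilic borate.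

Step 9
Reactants: 15 (R)-secondary pinacol boronate
Product: 18 (R)-isopropenyl compound bearing both triethylsilyl ethers and four MOM ethers, via isopropenylboron ate complex 16 (not isolated), via beta-iodoalkyl boronate 17 (not isolated)
Conditions: 2-bromopropene, t-BuLi, Et2O, −78 °C; 15, THF, −78 °C; I2, THF, −78 °C; NaOMe, MeOH, −78 °C to rt
Reagents that add atoms: 2-bromopropene C=C(C)Br
Why: Zweifel olefination, in which isopropenyllithium adds to boron (no carbonyl group competes in 15), iodine activates the alkenyl group, C2'' migrates from boron to carbon with retention of configuration, and methoxide-induced anti elimination of boron and iodide leaves the 1,1-disubstituted alkene.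

Step 10
Reactants: 18 (R)-isopropenyl bis(triethylsilyl) ether
Product: 19 (R)-diol with free propargylic and tertiary hydroxyl groups
Conditions: TBAF, THF, 0 °C to rt
Reagents that add atoms: none
Why: Fluoride-induced desilylation of both triethylsilyl ethers under conditions that leave MOM acetals, alkyne and alkene untouched.

Step 11
Reactants: 19 (R)-diol
Product: 20 (R)-ynone 1-{3-[(2R)-5-hydroxy-5-methyl-2-(prop-1-en-2-yl)hexyl]-6-methoxy-2,4-bis(methoxymethoxy)phenyl}-3-[2,4-bis(methoxymethoxy)phenyl]prop-2-yn-1-one
Conditions: activated MnO2, CH2Cl2, rt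
Reagents that add atoms: none
Why: MnO2 oxidation of a benzylic and propargylic alcohol, which spares the tertiary alcohol and the alkene and merges the two C4 epimers into one compound.

Step 12
Reactants: 20 (R)-ynone
Product: 22 target (R)-2-(2,4-dihydroxyphenyl)-7-hydroxy-8-[(2R)-5-hydroxy-5-methyl-2-(prop-1-en-2-yl)hexyl]-5-methoxy-4H-chromen-4-one, via tetrahydroxy ynone 21 (not isolated)
Conditions: HCl (1.25 M in MeOH), THF, rt to 40 °C
Reagents that add atoms: none
Why: Acid-catalysed methanolysis of the four MOM acetals followed by 6-endo-dig oxa-Michael addition of the freed C8a hydroxyl to the ynone carbon that bears ring B (activated by the protonated carbonyl and stabilised by the resorcinol ring), a known flavone synthesis from 2-hydroxyaryl ynones that does not touch C2''.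

Compound list
1 | 2,4-dihydroxy-6-methoxybenzaldehyde | O=Cc1c(O)cc(O)cc1OC | starting material
2 | 2,4-dihydroxy-3-iodo-6-methoxybenzaldehyde | O=Cc1c(O)c(I)c(O)cc1OC | intermediate
3 | 3-iodo-6-methoxy-2,4-bis(methoxymethoxy)benzaldehyde | O=Cc1c(OCOC)c(I)c(OCOC)cc1OC | intermediate
4 | 2,4-dihydroxybenzaldehyde | O=Cc1ccc(O)cc1O | starting material
5 | 2,4-bis(methoxymethoxy)benzaldehyde | O=Cc1ccc(OCOC)cc1OCOC | intermediate
6 | 1-ethynyl-2,4-bis(methoxymethoxy)benzene | C#Cc1ccc(OCOC)cc1OCOC | intermediate
7 | lithium acetylide of 6 (not isolated) | [Li]C#Cc1ccc(OCOC)cc1OCOC | intermediate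
8 | lithium alkoxide of the racemic propargylic alcohol from 7 and 3 (not isolated) | [Li]OC(C#Cc1ccc(OCOC)cc1OCOC)c1c(OCOC)c(I)c(OCOC)cc1OC | intermediate
9 | triethylsilyl ether of rac-1-[3-iodo-6-methoxy-2,4-bis(methoxymethoxy)phenyl]-3-[2,4-bis(methoxymethoxy)phenyl]prop-2-yn-1-ol | CC[Si](CC)(CC)OC(C#Cc1ccc(OCOC)cc1OCOC)c1c(OCOC)c(I)c(OCOC)cc1OC | intermediate
10 | 2-methylbut-3-en-2-ol | C=CC(C)(C)O | starting material
11 | triethyl[(2-methylbut-3-en-2-yl)oxy]silane | C=CC(C)(C)O[Si](CC)(CC)CC | intermediate
12 | 2-{3-methyl-3-[(triethylsilyl)oxy]butyl}-4,4,5,5-tetramethyl-1,3,2-dioxaborolane | CC[Si](CC)(CC)OC(C)(C)CCB1OC(C)(C)C(C)(C)O1 | intermediate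
13 | vinylmagnesium bromide | C=C[Mg]Br | starting material
14 | bromomagnesium vinyl{3-methyl-3-[(triethylsilyl)oxy]butyl}(pinacolato)borate (not isolated) | C=C[B-]1(CCC(C)(C)O[Si](CC)(CC)CC)OC(C)(C)C(C)(C)O1.[Mg+]Br | intermediate
15 | pinacol boronate, (R) at C2'' (boron, CH2-aryl, CH2CH2C(CH3)2OTES, H), epimers at the silyloxy carbon | CC1(C)OB(OC1(C)C)[C@H](CCC(C)(C)O[Si](CC)(CC)CC)Cc1c(OCOC)cc(OC)c(C(O[Si](CC)(CC)CC)C#Cc2ccc(OCOC)cc2OCOC)c1OCOC | intermediate
16 | lithium isopropenyl(alkyl)(pinacolato)borate from 15, (R) at C2'' (not isolated) | [Li+].C=C(C)[B-]1(OC(C)(C)C(C)(C)O1)[C@H](CCC(C)(C)O[Si](CC)(CC)CC)Cc1c(OCOC)cc(OC)c(C(O[Si](CC)(CC)CC)C#Cc2ccc(OCOC)cc2OCOC)c1OCOC | intermediate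
17 | beta-iodoalkyl tertiary boronate after migration of C2'', (R) at C2'' (not isolated) | ICC(C)(B1OC(C)(C)C(C)(C)O1)[C@H](CCC(C)(C)O[Si](CC)(CC)CC)Cc1c(OCOC)cc(OC)c(C(O[Si](CC)(CC)CC)C#Cc2ccc(OCOC)cc2OCOC)c1OCOC | intermediate
18 | isopropenyl compound, (R) at C2'', two TES ethers and four MOM ethers, epimers at the silyloxy carbon | C=C(C)[C@H](CCC(C)(C)O[Si](CC)(CC)CC)Cc1c(OCOC)cc(OC)c(C(O[Si](CC)(CC)CC)C#Cc2ccc(OCOC)cc2OCOC)c1OCOC | intermediate
19 | diol, (R) at C2'', free propargylic and tertiary OH, epimers at the carbinol carbon | C=C(C)[C@H](CCC(C)(C)O)Cc1c(OCOC)cc(OC)c(C(O)C#Cc2ccc(OCOC)cc2OCOC)c1OCOC | intermediate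
20 | 1-{3-[(2R)-5-hydroxy-5-methyl-2-(prop-1-en-2-yl)hexyl]-6-methoxy-2,4-bis(methoxymethoxy)phenyl}-3-[2,4-bis(methoxymethoxy)phenyl]prop-2-yn-1-one | C=C(C)[C@H](CCC(C)(C)O)Cc1c(OCOC)cc(OC)c(C(=O)C#Cc2ccc(OCOC)cc2OCOC)c1OCOC | intermediate
21 | 1-{2,4-dihydroxy-3-[(2R)-5-hydroxy-5-methyl-2-(prop-1-en-2-yl)hexyl]-6-methoxyphenyl}-3-(2,4-dihydroxyphenyl)prop-2-yn-1-one (not isolated) | C=C(C)[C@H](CCC(C)(C)O)Cc1c(O)cc(OC)c(C(=O)C#Cc2ccc(O)cc2O)c1O | intermediate
22 | 2-(2,4-dihydroxyphenyl)-7-hydroxy-8-[(2R)-5-hydroxy-5-methyl-2-(prop-1-en-2-yl)hexyl]-5-methoxy-4H-chromen-4-one | C=C(C)[C@H](CCC(C)(C)O)Cc1c(O)cc(OC)c2c(=O)cc(-c3ccc(O)cc3O)oc12 | target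

Total step count: 12. Longest linear sequence: 8 steps (1, 2, 5, 8, 9, 10, 11, 12).

Steps most likely to fail

Step 8. The hindered aryl–palladium, chelated by its ortho acetal oxygens, may be captured too slowly by the borate. Direct vinyl transfer, protodehalogenation or loss of facial selectivity could then take over.
- The fallback sets out from 9 and returns at 15.
- It sets the stereocentre before the union and makes the C8–C1'' bond by a two-component B-alkyl Suzuki–Miyaura coupling.
- Commercial 2-methylhex-5-en-2-ol is silylated (TESOTf, 2,6-lutidine) to triethyl[(2-methylhex-5-en-2-yl)oxy]silane F1.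
- Platinum-catalysed enantioselective diboration (B2pin2, Pt(dba)3, TADDOL-derived phosphonite) gives the (S)-1,2-bis(pinacol boronate) F2.
- Pd(OAc)2/RuPhos, KOH, THF–H2O, 70 °C then couples only the primary C–B bond of F2 with iodide 9 and delivers 15.

Step 12. Acid may ionise the tertiary alcohol, or protonate the isopropenyl group so that the 7-OH captures the cation and closes a chroman. Either process would compete with acetal cleavage and 6-endo ring closure.
- The fallback sets out from 20 and returns at 22.
- It avoids Brønsted acid and separates deprotection from ring closure.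
- TMSOTf/2,2'-bipyridyl in MeCN at 0 °C exchanges the four aryl MOM groups for silyl groups and silylates the tertiary alcohol, giving the pentakis(trimethylsilyl) ynone F3.
- KF/18-crown-6 in DMF then frees the phenoxides under aprotic conditions, where the C8a oxygen closes the pyranone by 6-endo-dig addition. Aqueous work-up gives 22.

Step 1. Iodination may go to C5 or occur twice.
- The fallback sets out from 1 and returns at 3, bypassing 2.
- It moves regiocontrol from electrophilic substitution to directed ortho-metalation.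
- Compound 1 is first protected (NaH, MOMCl) to 6-methoxy-2,4-bis(methoxymethoxy)benzaldehyde F4.
- Lithium N,N,N'-trimethylethylenediamide (THF, −20 °C) masks the aldehyde as the lithium alpha-amino alkoxide F5.
- n-BuLi lithiates C3, the site flanked by two OMOM groups, to give the C3-lithio alkoxide F6.
- I2 gives the iodinated alkoxide F7, which collapses to 3 on aqueous work-up.

Further compounds
F1 | step 8 | triethyl[(2-methylhex-5-en-2-yl)oxy]silane | C=CCCC(C)(C)O[Si](CC)(CC)CC
F2 | step 8 | (S)-2,2'-{5-methyl-5-[(triethylsilyl)oxy]hexane-1,2-diyl}bis(4,4,5,5-tetramethyl-1,3,2-dioxaborolane) | CC1(C)OB(OC1(C)C)[C@H](CCC(C)(C)O[Si](CC)(CC)CC)CB1OC(C)(C)C(C)(C)O1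
F3 | step 12 | pentakis(trimethylsilyl) ether of ynone 21, (R) at C2'' | C=C(C)[C@H](CCC(C)(C)O[Si](C)(C)C)Cc1c(O[Si](C)(C)C)cc(OC)c(C(=O)C#Cc2ccc(O[Si](C)(C)C)cc2O[Si](C)(C)C)c1O[Si](C)(C)C
F4 | step 1 | 6-methoxy-2,4-bis(methoxymethoxy)benzaldehyde | O=Cc1c(OCOC)cc(OCOC)cc1OC
F5 | step 1 | lithium alpha-amino alkoxide of F4 | [Li]OC(N(C)CCN(C)C)c1c(OCOC)cc(OCOC)cc1OC
F6 | step 1 | C3-lithio derivative of F5 | [Li]OC(N(C)CCN(C)C)c1c(OCOC)c([Li])c(OCOC)cc1OC
F7 | step 1 | C3-iodo derivative of F5 | [Li]OC(N(C)CCN(C)C)c1c(OCOC)c(I)c(OCOC)cc1OC
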